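The cyclohexane ring C5–C10 (elemane numbering) is traced to 3,5-dimethoxybenzoic acid, whose ring is remodelled rather than kept. Birch alkylation gives an achiral cyclohexadiene acid; its carboxyl (C1, later the vinyl carbon) carries a β-acyloxy enone as tether. Under a chiral acid one of the two enantiotopic enol ethers becomes the diene terminus and an intramolecular Diels–Alder reaction forms C5–C6 and C7–C8 at once, giving a bicyclo[2.2.2]octene with a γ-lactone. The step exploits the cis relation of the C6 oxygen to C1 on C10 and the 1,3-oxygen pattern at C6/C8. Retro-aldol opening later cleaves C8–C15, so the old arene carbons C4 and C15 become the acrolein side chain on C5.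

Key step: step 3

Numbering: the elemane locants of the target are used for every compound. The ring is C5–C10. C10 carries the vinyl group C1=C2 and C14 (the CH2OAc carbon). C5 carries C4(=C3)–C15HO. The lactone is O–C6, C7–C11(=C13)–C12(=O). The ester oxygen is on C8. β is the ring face that carries C14, α the face that carries C1. In compounds 2–10, C15 is the ring CH or CH2 between the methoxy-bearing carbons C4 and C8.

The enantiomer of the acid catalyst that leads to 6 as drawn is used in step 3.

Step 1
Reactants: 1 3,5-dimethoxybenzoic acid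
Product: 2 Birch acid
Conditions: Li, NH3(l)/THF, −78 °C; then (i-Pr)3SiOCH2Cl, −78 °C; NH4Cl, careful acidification to pH 5 at 0 °C
Reagents that add atoms: (triisopropylsiloxy)methyl chloride ClCO[Si](C(C)C)(C(C)C)C(C)C
Why: Birch reductive alkylation, in which the carboxylate-stabilised cyclohexadienyl dianion is alkylated at the ipso carbon (C10) by the reactive α-chloro ether, should give the achiral bis(enol ether) acid with C14 in place.

Step 2
Reactants: 2 Birch acid; 3 but-3-yn-2-one
Product: 4 enol ester
Conditions: DABCO (10 mol%), CH2Cl2, 0 °C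
Reagents that add atoms: none
Why: amine-catalysed conjugate (oxa-Michael) addition of the carboxylic acid to the ynone should give the (E)-β-acyloxy enone under basic conditions that leave the enol ethers intact.

Step 3
Reactants: 4 enol ester
Product: 6 tricyclic lactone adduct, via conjugated diene 5 (not isolated)
Conditions: 3,3'-bis(2,4,6-triisopropylphenyl)-1,1'-binaphthyl-2,2'-diyl N-triflylphosphoramide (10 mol%, the enantiomer that gives 6), 4 Å molecular sieves, toluene, −78 to −20 °C; Et3N quench
Reagents that add atoms: none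
Why: Proposed new method: the strong chiral Brønsted acid should protonate an enol ether of 4 reversibly at C9 or C5 and so equilibrate the achiral 1,4-diene with both enantiomers of the conjugated 1,3-dimethoxydiene (5 and its mirror image), while the same acid, hydrogen-bonded to the enone, accelerates an asynchronous intramolecular Diels–Alder reaction of only one of them (a dynamic kinetic resolution of interconverting dienes); the closest known reaction types are the chiral N-triflylphosphoramide-catalysed Diels–Alder reaction of enones with oxygenated dienes and the acid- or metal-mediated conjugation of Birch dienes before cycloaddition. The γ-lactone ring (C1, O, C6, C5, C10) closes through the three-atom tether as in a type 1 intramolecular Diels–Alder reaction (5-exo in the stepwise limit), and the carbocycle C5–C6–C7–C8–C9–C10 closes by the [4+2] bond pair C5–C6 and C7–C8, the second bond being a six-membered Michael-type closure onto the vinylogous oxocarbenium ion. C10 and the absolute sense are set by the catalyst, which decides whether C5 or C9 becomes the diene terminus; C6 is set by the tether (its oxygen must be cis to C1, on the α face); C7 follows from the (E)-alkene by suprafacial addition (acetyl trans to the C6 oxygen); the bridgeheads C5 and C8 follow from the bicycle. The step needs regioselectivity (C5 to C6, not to C7) and selection between the enantiotopic ring halves: the first is secured by the polarity match of the nucleophilic diene terminus C5 with the β-carbon C6 and by the five-membered tether, the second rests on the catalyst.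

Step 4
Reactants: 6 tricyclic lactone adduct
Product: 7 vinyl triflate
Conditions: KN(SiMe3)2, THF, −78 °C; then PhNTf2, −78 to 0 °C
Reagents that add atoms: N-phenylbis(trifluoromethanesulfonimide) O=S(=O)(N(c1ccccc1)S(=O)(=O)C(F)(F)F)C(F)(F)F
Why: kinetic deprotonation of the methyl ketone at its methyl group (C13) by the hindered amide base and O-triflation of the enolate should give the terminal vinyl triflate, which removes the C11 carbonyl before the later retro-aldol step and prepares C11 for carbonylation.

Step 5
Reactants: 7 vinyl triflate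
Product: 8 lactol
Conditions: i-Bu2AlH (1.2 equiv), CH2Cl2, −78 °C; aqueous sodium potassium tartrate
Reagents that add atoms: none
Why: partial reduction of a lactone by a dialkylaluminium hydride at low temperature stops at the tetrahedral aluminium acetal and should give the bridged lactol on work-up, with the vinyl triflate and the enol ether untouched.

Step 6
Reactants: 8 lactol
Product: 10 bicyclic C6 silyl ether, via bicyclic C6 alcohol 9 (not isolated)
Conditions: Ph3PCH3Br, KN(SiMe3)2, THF, 0 °C to rt; then work-up and, on the crude alcohol, t-BuMe2SiOTf, 2,6-lutidine, CH2Cl2, −78 to 0 °C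
Reagents that add atoms: methylenetriphenylphosphorane C=P(c1ccccc1)(c1ccccc1)c1ccccc1; tert-butyldimethylsilyl trifluoromethanesulfonate CC(C)(C)[Si](C)(C)OS(=O)(=O)C(F)(F)F
Why: Wittig methylenation of the open hydroxy aldehyde form of the lactol should turn C1 into the C10 vinyl group and release the C6 hydroxyl, which is silylated at once so that it stays masked until the lactone is closed.

Step 7
Reactants: 10 bicyclic C6 silyl ether
Product: 12 cyclohexanone diketone, via bicyclic methoxy ketone 11 (not isolated)
Conditions: aq. HCl (1 M), THF, rt to 40 °C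
Reagents that add atoms: water O
Why: acid hydrolysis of the enol ether gives the C4 ketone, and the bridgehead β-methoxy ketone should then undergo an acid-mediated retro-aldol (Grob-type) cleavage of the C8–C15 bond, driven by release of the bicyclo[2.2.2]octane strain and by hydrolysis of the C8 oxocarbenium ion, to give the cyclohexanone in which the substituents on C5, C6 and C7 are all equatorial (C5 and C7 are epimerisable and this is their stable arrangement).

Step 8
Reactants: 12 cyclohexanone diketone
Product: 13 axial 8β-alcohol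
Conditions: LiBH(s-Bu)3 (L-Selectride, 1.05 equiv), THF, −78 °C; aq. NH4Cl
Reagents that add atoms: none
Why: bulky hydride reduction, in which the ring ketone should react ahead of the hindered α-branched methyl ketone and equatorial attack (the axial path is blocked by the axial CH2OSi group on C10) should give the axial 8β-alcohol.

Step 9
Reactants: 13 axial 8β-alcohol
Product: 14 isopropenyl alcohol
Conditions: Ph3PCH3Br, KN(SiMe3)2 (3 equiv), THF, 0 to 40 °C
Reagents that add atoms: methylenetriphenylphosphorane C=P(c1ccccc1)(c1ccccc1)c1ccccc1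
Why: Wittig methylenation of the remaining methyl ketone, with the C8 hydroxyl carried as its alkoxide, should give the isopropenyl group in which the new CH2 is C3 and the old methyl is the future C15.

Step 10
Reactants: 15 2-(bromomethyl)acrylic acid; 16 4-methoxybenzyl alcohol
Product: 17 PMB-protected hydroxymethacrylic acid
Conditions: NaH (2.2 equiv), THF, 0 °C to rt; then aq. HCl to pH 3
Reagents that add atoms: none
Why: Williamson-type substitution, in which the alkoxide should displace the allylic bromide of the carboxylate (direct SN2 and SN2' give the same product).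

Step 11
Reactants: 14 isopropenyl alcohol; 17 PMB-protected hydroxymethacrylic acid
Product: 18 8α-ester
Conditions: PPh3, DIAD, toluene, 0 °C to rt
Reagents that add atoms: none
Why: Mitsunobu esterification, in which SN2 displacement of the oxyphosphonium group of the axial 8β-alcohol by the carboxylate should give the equatorial 8α-ester with inversion while the C6 oxygen is masked.

Step 12
Reactants: 18 8α-ester
Product: 19 C6,C14-diol
Conditions: HF·pyridine, pyridine, THF, 0 °C to rt
Reagents that add atoms: none
Why: fluoride-mediated cleavage of both silyl ethers under buffered, non-basic conditions should free the C6 and C14 hydroxyls without acyl migration and without loss of the vinyl triflate or the 4-methoxybenzyl ether.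

Step 13
Reactants: 19 C6,C14-diol
Product: 20 methylene lactone alcohol
Conditions: Pd(PPh3)4 (10 mol%), CO (1 atm), n-Bu3N, MeCN, 65 °C
Reagents that add atoms: carbon monoxide [C-]#[O+]
Why: palladium-catalysed carbonylative lactonisation, in which oxidative addition of zerovalent palladium into the vinyl triflate, CO insertion and capture of the acylpalladium by the C6 hydroxyl (the only one that can close a five-membered ring) should give the trans-fused α-methylene-γ-lactone.

Step 14
Reactants: 20 methylene lactone alcohol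
Product: 21 C14 acetate
Conditions: Ac2O, pyridine, DMAP (cat.), CH2Cl2, 0 °C
Reagents that add atoms: acetic anhydride CC(=O)OC(C)=O
Why: nucleophile-catalysed acylation of the only free hydroxyl (C14) should give the acetate.

Step 15
Reactants: 21 C14 acetate
Product: 23 enal PMB ether, via allylic alcohol 22 (not isolated)
Conditions: SeO2 (0.5 equiv), t-BuOOH, CH2Cl2, rt; then MnO2, CH2Cl2, rt
Reagents that add atoms: selenium dioxide O=[Se]=O; tert-butyl hydroperoxide CC(C)(C)OO
Why: allylic oxidation by SeO2 (ene reaction, then [2,3]-sigmatropic shift) should occur at the methyl group of the only electron-rich alkene that has allylic hydrogens (the vinyl group has none and the other alkenes are electron-poor), and MnO2 completes the oxidation of the allylic alcohol to the enal.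

Step 16
Reactants: 23 enal PMB ether
Product: 24 target CNP0185525.1
Conditions: DDQ, CH2Cl2/pH 7 phosphate buffer, 0 °C to rt
Reagents that add atoms: none
Why: oxidative cleavage of the 4-methoxybenzyl ether (hydride abstraction to the oxocarbenium ion, then hydrolysis) should free the allylic hydroxyl under neutral conditions that spare the enal, both esters and the methylene lactone.

Compound list

1 | 3,5-dimethoxybenzoic acid | COc1cc(OC)cc(c1)C(=O)O | starting material
2 | 3,5-dimethoxy-1-[(triisopropylsilyloxy)methyl]cyclohexa-2,5-diene-1-carboxylic acid (achiral) | OC(=O)C1(CO[Si](C(C)C)(C(C)C)C(C)C)C=C(OC)CC(OC)=C1 | intermediate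
3 | but-3-yn-2-one | CC(=O)C#C | starting material
4 | (E)-3-oxobut-1-en-1-yl 3,5-dimethoxy-1-[(triisopropylsilyloxy)methyl]cyclohexa-2,5-diene-1-carboxylate (achiral) | CC(=O)/C=C/OC(=O)C1(CO[Si](C(C)C)(C(C)C)C(C)C)C=C(OC)CC(OC)=C1 | intermediate
5 | conjugated isomer of 4: cyclohexa-2,4-diene with C5=C4 and C15=C8 double bonds and C9 as CH2; enantiomer shown | CC(=O)/C=C/OC(=O)[C@@]1(CO[Si](C(C)C)(C(C)C)C(C)C)C=C(OC)C=C(OC)C1 | intermediate
6 | bicyclo[2.2.2]octene adduct: bridgeheads C5 (H) and C8 (OMe); bridges C4(OMe)=C15H, C6–C7 and C9–C10; γ-lactone C10–C1(=O)–O–C6 on the α face; 7β-acetyl; 10β-CH2OSi(i-Pr)3 | O=C1O[C@H]2[C@H](C(C)=O)[C@]3(OC)C=C(OC)[C@H]2[C@@]1(CO[Si](C(C)C)(C(C)C)C(C)C)C3 | intermediate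
7 | as 6, with 1-(trifluoromethanesulfonyloxy)vinyl on C7 in place of acetyl | O=C1O[C@H]2[C@H](C(=C)OS(=O)(=O)C(F)(F)F)[C@]3(OC)C=C(OC)[C@H]2[C@@]1(CO[Si](C(C)C)(C(C)C)C(C)C)C3 | intermediate
8 | as 7, with the lactone carbonyl C1 reduced to the lactol (C1–OH, either configuration at C1) | OC1O[C@H]2[C@H](C(=C)OS(=O)(=O)C(F)(F)F)[C@]3(OC)C=C(OC)[C@H]2[C@@]1(CO[Si](C(C)C)(C(C)C)C(C)C)C3 | intermediate
9 | bicyclo[2.2.2]octene with 10α-vinyl, 10β-CH2OSi(i-Pr)3, 6α-OH, 7β-[1-(triflyloxy)vinyl], 8-OMe, C4(OMe)=C15H | C=C[C@]1(CO[Si](C(C)C)(C(C)C)C(C)C)C[C@@]2(OC)C=C(OC)[C@@H]1[C@@H](O)[C@@H]2C(=C)OS(=O)(=O)C(F)(F)F | intermediate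
10 | 6α-O-tert-butyldimethylsilyl ether of 9 | C=C[C@]1(CO[Si](C(C)C)(C(C)C)C(C)C)C[C@@]2(OC)C=C(OC)[C@@H]1[C@@H](O[Si](C)(C)C(C)(C)C)[C@@H]2C(=C)OS(=O)(=O)C(F)(F)F | intermediate
11 | as 10, with the enol ether hydrolysed: C4 ketone, C15H2, bridgehead 8-OMe | C=C[C@]1(CO[Si](C(C)C)(C(C)C)C(C)C)C[C@@]2(OC)CC(=O)[C@@H]1[C@@H](O[Si](C)(C)C(C)(C)C)[C@@H]2C(=C)OS(=O)(=O)C(F)(F)F | intermediate
12 | cyclohexanone (C8=O) with 5β-acetyl, 6α-OSiMe2t-Bu, 7β-[1-(triflyloxy)vinyl], 10α-vinyl, 10β-CH2OSi(i-Pr)3 | C=C[C@]1(CO[Si](C(C)C)(C(C)C)C(C)C)CC(=O)[C@@H](C(=C)OS(=O)(=O)C(F)(F)F)[C@H](O[Si](C)(C)C(C)(C)C)[C@H]1C(C)=O | intermediate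
13 | as 12, with C8 reduced to the axial 8β-alcohol | C=C[C@]1(CO[Si](C(C)C)(C(C)C)C(C)C)C[C@@H](O)[C@@H](C(=C)OS(=O)(=O)C(F)(F)F)[C@H](O[Si](C)(C)C(C)(C)C)[C@H]1C(C)=O | intermediate
14 | as 13, with 5β-isopropenyl in place of acetyl | C=C[C@]1(CO[Si](C(C)C)(C(C)C)C(C)C)C[C@@H](O)[C@@H](C(=C)OS(=O)(=O)C(F)(F)F)[C@H](O[Si](C)(C)C(C)(C)C)[C@H]1C(C)=C | intermediate
15 | 2-(bromomethyl)acrylic acid | OC(=O)C(=C)CBr | starting material
16 | 4-methoxybenzyl alcohol | COc1ccc(CO)cc1 | starting material
17 | 2-{[(4-methoxybenzyl)oxy]methyl}acrylic acid | OC(=O)C(=C)COCc1ccc(OC)cc1 | intermediate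
18 | 8α-ester of 17 (C8 inverted relative to 14), otherwise as 14 | C=C[C@]1(CO[Si](C(C)C)(C(C)C)C(C)C)C[C@H](OC(=O)C(=C)COCc2ccc(OC)cc2)[C@@H](C(=C)OS(=O)(=O)C(F)(F)F)[C@H](O[Si](C)(C)C(C)(C)C)[C@H]1C(C)=C | intermediate
19 | as 18, with free 6α-OH and free C14–OH | C=C[C@]1(CO)C[C@H](OC(=O)C(=C)COCc2ccc(OC)cc2)[C@@H](C(=C)OS(=O)(=O)C(F)(F)F)[C@H](O)[C@H]1C(C)=C | intermediate
20 | trans-fused 12,6α-olide with 11(13)-methylene, 8α-ester of 17, 5β-isopropenyl, 10α-vinyl, 10β-CH2OH | C=C[C@]1(CO)C[C@H](OC(=O)C(=C)COCc3ccc(OC)cc3)[C@H]2C(=C)C(=O)O[C@@H]2[C@H]1C(C)=C | intermediate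
21 | C14 acetate of 20 | C=C[C@]1(COC(C)=O)C[C@H](OC(=O)C(=C)COCc3ccc(OC)cc3)[C@H]2C(=C)C(=O)O[C@@H]2[C@H]1C(C)=C | intermediate
22 | as 21, with the side chain on C5 as C4(=C3H2)–C15H2OH | C=C[C@]1(COC(C)=O)C[C@H](OC(=O)C(=C)COCc3ccc(OC)cc3)[C@H]2C(=C)C(=O)O[C@@H]2[C@H]1C(=C)CO | intermediate
23 | as 21, with the side chain on C5 as C4(=C3H2)–C15HO (4-methoxybenzyl ether of the target) | C=C[C@]1(COC(C)=O)C[C@H](OC(=O)C(=C)COCc3ccc(OC)cc3)[C@H]2C(=C)C(=O)O[C@@H]2[C@H]1C(=C)C=O | intermediate
24 | CNP0185525.1: 14-acetoxy-8α-[2-(hydroxymethyl)acryloyloxy]-15-oxoelema-1,3,11(13)-trien-12,6α-olide | C=C[C@]1(COC(C)=O)C[C@H](OC(=O)C(=C)CO)[C@H]2C(=C)C(=O)O[C@@H]2[C@H]1C(=C)C=O | target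

Total step count: 16 (15 in the main line, 1 for acid 17).
Longest linear sequence: 15 steps (steps 1–9 and 11–16).

Steps most likely to fail

1. Step 3 (Proposed new method). The catalyst may not distinguish the two interconverting enantiomeric dienes well enough, or the acid may destroy the enol ethers before cycloaddition. Fallback with known chemistry, setting out from 4: RhCl(PPh3)3 (5 mol%) in toluene at 90 °C conjugates the diene and the thermal intramolecular Diels–Alder reaction gives the racemic tricyclic lactone adduct F1. This is taken through steps 4 and 5 and the Wittig stage of step 6 to the racemic vinyl triflate F2, the racemic lactol F3 and the racemic bicyclic C6 alcohol F4. Acylation of F4 with (1S)-camphanic chloride (DMAP, pyridine, CH2Cl2) gives two diastereomeric esters, the (1S)-camphanate of 9 F5 and the (1S)-camphanate of the mirror image of 9 F6, which are separated by chromatography. K2CO3 in MeOH cleaves F5 to 9, which is silylated as in step 6 and so returns to the route at 10.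

2. Step 11. The activated axial alcohol may undergo E2 elimination (anti-periplanar axial hydrogens on C7 and C9) in place of substitution. Fallback, setting out from 14: Oppenauer/Meerwein–Ponndorf–Verley equilibration (Al(Oi-Pr)3, a little acetone, i-PrOH/toluene, 80 °C) passes through the C8 ketone F7 (not isolated) and should settle on the equatorial 8α-alcohol F8, the more stable epimer because the 1,3-diaxial contact with the C10 substituent is lost. Yamaguchi esterification of F8 with 17 (2,4,6-trichlorobenzoyl chloride, Et3N, then DMAP, toluene) then gives 18 with retention.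

3. Step 15. The allylic oxidation may attack the C5–H bond as well as the methyl group, or over-oxidise. Fallback, setting out from 21: ene-type allylic chlorination (N-chlorosuccinimide, PhSeCl (cat.), CH2Cl2, rt) gives the allylic chloride F9, and Kornblum oxidation (AgBF4, DMSO, rt; then Et3N) converts it into 23.

Further compounds

F1 | step 3 | racemic tricyclic lactone adduct (6 and its mirror image; one enantiomer drawn) | O=C1O[C@H]2[C@H](C(C)=O)[C@]3(OC)C=C(OC)[C@H]2[C@@]1(CO[Si](C(C)C)(C(C)C)C(C)C)C3
F2 | step 3 | racemic vinyl triflate (7 and its mirror image; one enantiomer drawn) | O=C1O[C@H]2[C@H](C(=C)OS(=O)(=O)C(F)(F)F)[C@]3(OC)C=C(OC)[C@H]2[C@@]1(CO[Si](C(C)C)(C(C)C)C(C)C)C3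
F3 | step 3 | racemic lactol (8 and its mirror image; one enantiomer drawn) | OC1O[C@H]2[C@H](C(=C)OS(=O)(=O)C(F)(F)F)[C@]3(OC)C=C(OC)[C@H]2[C@@]1(CO[Si](C(C)C)(C(C)C)C(C)C)C3
F4 | step 3 | racemic bicyclic C6 alcohol (9 and its mirror image; one enantiomer drawn) | C=C[C@]1(CO[Si](C(C)C)(C(C)C)C(C)C)C[C@@]2(OC)C=C(OC)[C@@H]1[C@@H](O)[C@@H]2C(=C)OS(=O)(=O)C(F)(F)F
F5 | step 3 | (1S)-camphanate of 9 | C=C[C@]1(CO[Si](C(C)C)(C(C)C)C(C)C)C[C@@]2(OC)C=C(OC)[C@@H]1[C@@H](OC(=O)[C@@]34CC[C@@](C)(C(=O)O3)C4(C)C)[C@@H]2C(=C)OS(=O)(=O)C(F)(F)F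
F6 | step 3 | (1S)-camphanate of the mirror image of 9 | C=C[C@@]1(CO[Si](C(C)C)(C(C)C)C(C)C)C[C@]2(OC)C=C(OC)[C@H]1[C@H](OC(=O)[C@@]34CC[C@@](C)(C(=O)O3)C4(C)C)[C@H]2C(=C)OS(=O)(=O)C(F)(F)F
F7 | step 11 | C8 ketone of 14 (not isolated) | C=C[C@]1(CO[Si](C(C)C)(C(C)C)C(C)C)CC(=O)[C@@H](C(=C)OS(=O)(=O)C(F)(F)F)[C@H](O[Si](C)(C)C(C)(C)C)[C@H]1C(C)=C
F8 | step 11 | equatorial 8α-alcohol (C8 epimer of 14) | C=C[C@]1(CO[Si](C(C)C)(C(C)C)C(C)C)C[C@H](O)[C@@H](C(=C)OS(=O)(=O)C(F)(F)F)[C@H](O[Si](C)(C)C(C)(C)C)[C@H]1C(C)=C
F9 | step 15 | allylic chloride: as 21, with the side chain on C5 as C(=CH2)CH2Cl | C=C[C@]1(COC(C)=O)C[C@H](OC(=O)C(=C)COCc3ccc(OC)cc3)[C@H]2C(=C)C(=O)O[C@@H]2[C@H]1C(=C)CCl
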